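## Retrosynthetic overview

1. The catechol is unveiled last by Dakin oxidation of a C6 formyl group. Earlier, the same formyl group activates an aryl fluoride, so the O1–C8a ether is made by SNAr from a tertiary propargylic alkoxide without touching C2.
2. Key disconnection C4–C4a: a cationic gold-catalysed 6-endo-dig hydroarylation of the aryl propargyl ether closes the pyran ring and creates C3=C4 from an alkyne. It is possible because C4a is the only free position ortho to O1 (C8 carries OMe), lies between the oxygen-bearing C5 and C8a, and the fully substituted C2 holds an ethynyl group that can reach only C4a, so the C2–O1 bond is never broken.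
3. C2 is set by Sharpless epoxidation of an E trisubstituted allylic alcohol and carried through the epoxy chloride into the (S)-alkynyl carbinol.
4. The cyclohexane stereocentres come from a chiral-imine Michael addition of 2,6-dimethylcyclohexanone to methyl vinyl ketone and Robinson annulation to a trans-dimethyl octalone. This temporary enone ring fixes the CHMe centre by equilibration and is then cut open by Eschenmoser–Tanabe fragmentation to a ring ketone (methylenated) and a terminal alkyne (carboaluminated).
5. Ring order: cyclohexane (bought) → temporary enone ring (made, then cleaved) → arene (bought, formylated) → pyran ring (key step, last).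

Key step: step 14

Remark: in step 1 the chiral ketimine is assumed to add with the facial sense usual for (S)-1-phenylethylamine imines of 2-alkylcyclohexanones, which corresponds to the (R) quaternary centre; were the sense reversed, the (R)-amine would be used.

## Route

Step 1
Reactants: 1 2,6-dimethylcyclohexanone (cis/trans mixture); 2 (S)-1-phenylethylamine; 3 methyl vinyl ketone
Product: 6 (2R)-2,6-dimethyl-2-(3-oxobutyl)cyclohexan-1-one as a mixture of C6 epimers, via ketimine 4 (not isolated), via Michael adduct ketimine 5 (not isolated)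
Conditions: 2, TsOH·H2O (cat.), toluene, Dean–Stark, reflux; concentrate; 3, THF, rt to 40 °C; then 10% aq. AcOH, rt
Reagents that add atoms: water, O
Why: Deracemising Michael addition of a chiral ketimine through its more substituted secondary enamine tautomer (aza-ene-type transfer of N–H to the enone), in which the phenyl group of the auxiliary should shield one enamine face and so set the (R) quaternary centre, while the C6 methyl centre stays a mixture that is corrected in step 2.

Step 2
Reactants: 6 (2R)-2,6-dimethyl-2-(3-oxobutyl)cyclohexan-1-one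
Product: 8 (4aR,8R)-4a,8-dimethyl-4,4a,5,6,7,8-hexahydronaphthalen-2(3H)-one, via ketol 7 (not isolated)
Conditions: NaOMe, MeOH, reflux
Reagents that add atoms: none
Why: Intramolecular aldol condensation (second stage of a Robinson annulation) under equilibrating conditions, in which C8 epimerises through the extended dienolate and should settle with its methyl equatorial and trans to the angular C4a methyl (the arrangement that avoids a 1,3-diaxial methyl–methyl contact), any minor cis isomer being removed at this rigid bicyclic stage.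

Step 3
Reactants: 8 (4aR,8R)-4a,8-dimethyl-4,4a,5,6,7,8-hexahydronaphthalen-2(3H)-one
Product: 9 (4aR,8R)-1,8a-epoxy-4a,8-dimethyloctahydronaphthalen-2(1H)-one as a mixture of epoxide diastereomers
Conditions: 30% aq. H2O2, NaOH (cat.), MeOH, 0 °C to rt
Reagents that add atoms: hydrogen peroxide, OO
Why: Weitz–Scheffer nucleophilic epoxidation of the enone; the two new epoxide centres are destroyed in step 4, so their configuration is immaterial.

Step 4
Reactants: 9 (4aR,8R)-1,8a-epoxy-4a,8-dimethyloctahydronaphthalen-2(1H)-one
Product: 11 (2R,6R)-2-(but-3-yn-1-yl)-2,6-dimethylcyclohexan-1-one, via tosylhydrazone 10 (not isolated)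
Conditions: TsNHNH2, AcOH/CH2Cl2 (1:1), −20 °C to rt
Reagents that add atoms: none
Why: Eschenmoser–Tanabe fragmentation, in which the tosylhydrazone opens the epoxide and the C1–C8a bond then breaks with loss of N2 and sulfinate, removing the temporary ring and giving the ring ketone and the terminal alkyne under mildly acidic conditions that should not epimerise the α-methyl centre.

Step 5
Reactants: 11 (2R,6R)-2-(but-3-yn-1-yl)-2,6-dimethylcyclohexan-1-one
Product: 12 (1R,3R)-1-(but-3-yn-1-yl)-1,3-dimethyl-2-methylidenecyclohexane
Conditions: Zn, CH2Br2, TiCl4 (pre-aged reagent, excess), THF/CH2Cl2, 0 °C to rt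
Reagents that add atoms: dibromomethane, BrCBr
Why: Takai–Lombardo methylenation with a non-basic zinc/titanium methylene reagent, chosen because a basic Wittig ylide could epimerise the methyl-bearing α-centre of this hindered ketone, which becomes configurationally fixed once the carbonyl is gone.

Step 6
Reactants: 12 (1R,3R)-1-(but-3-yn-1-yl)-1,3-dimethyl-2-methylidenecyclohexane
Product: 14 (2E)-5-[(1R,3R)-1,3-dimethyl-2-methylidenecyclohexyl]-3-methylpent-2-en-1-ol, via alkenylalane 13 (not isolated)
Conditions: Me3Al, Cp2ZrCl2 (cat.), CH2Cl2, 0 °C to rt; then THF, n-BuLi, −78 °C; (CH2O)n, −78 °C to rt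
Reagents that add atoms: trimethylaluminium, C[Al](C)C; paraformaldehyde (as formaldehyde), C=O
Why: Negishi zirconium-catalysed syn-carboalumination puts methyl on the internal alkyne carbon with aluminium cis to it, and the alanate formed with n-BuLi is hydroxymethylated with retention, so the E trisubstituted allylic alcohol should result while the hindered 1,1-disubstituted alkene stays untouched.

Step 7
Reactants: 14 (2E)-5-[(1R,3R)-1,3-dimethyl-2-methylidenecyclohexyl]-3-methylpent-2-en-1-ol
Product: 15 [(2S,3S)-3-{2-[(1R,3R)-1,3-dimethyl-2-methylidenecyclohexyl]ethyl}-3-methyloxiran-2-yl]methanol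
Conditions: Ti(OiPr)4 (cat.), L-(+)-diethyl tartrate (cat.), t-BuOOH, 4 Å MS, CH2Cl2, −20 °C
Reagents that add atoms: tert-butyl hydroperoxide, CC(C)(C)OO
Why: Sharpless asymmetric epoxidation, in which L-(+)-diethyl tartrate should direct oxygen to the face of the E allylic alcohol that gives the (2S,3S)-epoxide, fixing the future C2 of the chromene by reagent control independent of the remote ring centres.

Step 8
Reactants: 15 [(2S,3S)-3-{2-[(1R,3R)-1,3-dimethyl-2-methylidenecyclohexyl]ethyl}-3-methyloxiran-2-yl]methanol
Product: 16 (2R,3S)-2-(chloromethyl)-3-{2-[(1R,3R)-1,3-dimethyl-2-methylidenecyclohexyl]ethyl}-3-methyloxirane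
Conditions: PPh3, CCl4, NaHCO3, reflux
Reagents that add atoms: tetrachloromethane, ClC(Cl)(Cl)Cl
Why: Appel chlorination of the primary alcohol under buffered conditions that leave the epoxide and both stereocentres intact (the descriptor at C2 changes only because chlorine raises the priority of the CH2 group).

Step 9
Reactants: 16 (2R,3S)-2-(chloromethyl)-3-{2-[(1R,3R)-1,3-dimethyl-2-methylidenecyclohexyl]ethyl}-3-methyloxirane
Product: 18 (3S)-5-[(1R,3R)-1,3-dimethyl-2-methylidenecyclohexyl]-3-methylpent-1-yn-3-ol, via chlorovinyl carbinolate 17 (not isolated)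
Conditions: n-BuLi (3.2 equiv), THF, −78 to −30 °C; aq. NH4Cl
Reagents that add atoms: none
Why: Base-induced double elimination of a 2,3-epoxy chloride (α-deprotonation with epoxide opening to a chlorovinyl carbinolate, then dehydrochlorination) gives the terminal propargylic alcohol, and since the C3–O bond is never broken the tertiary centre is retained.

Step 10
Reactants: 19 3-fluoro-4-methoxyphenol
Product: 20 4-fluoro-2-hydroxy-5-methoxybenzaldehyde
Conditions: MgCl2, Et3N, (CH2O)n, MeCN, reflux; aq. HCl work-up
Reagents that add atoms: paraformaldehyde (as formaldehyde), C=O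
Why: Magnesium-mediated ortho-formylation of a phenol (Casnati–Skattebøl), in which the chelated magnesium phenoxide should direct formaldehyde to the less hindered ortho position para to fluorine and a second formaldehyde oxidises the benzylic alkoxide.

Step 11
Reactants: 20 4-fluoro-2-hydroxy-5-methoxybenzaldehyde
Product: 21 4-fluoro-5-methoxy-2-(methoxymethoxy)benzaldehyde
Conditions: MOMCl, i-Pr2NEt, CH2Cl2, 0 °C to rt
Reagents that add atoms: chloromethyl methyl ether, COCCl
Why: Standard O-alkylation to the methoxymethyl ether, which keeps the phenol from forming a ring-deactivating phenoxide in the SNAr step.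

Step 12
Reactants: 18 (3S)-5-[(1R,3R)-1,3-dimethyl-2-methylidenecyclohexyl]-3-methylpent-1-yn-3-ol; 21 4-fluoro-5-methoxy-2-(methoxymethoxy)benzaldehyde
Product: 22 4-{[(3S)-5-[(1R,3R)-1,3-dimethyl-2-methylidenecyclohexyl]-3-methylpent-1-yn-3-yl]oxy}-5-methoxy-2-(methoxymethoxy)benzaldehyde
Conditions: 18, KN(SiMe3)2 (1.0 equiv), THF, 0 °C; then 21, THF/DMF, 0 °C to rt
Reagents that add atoms: none
Why: Nucleophilic aromatic substitution (addition–elimination) of the fluoride para to the formyl group by the tertiary potassium alkoxide, in which oxygen is the nucleophile so the carbinol centre is carried over with retention.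

Step 13
Reactants: 22 4-{[(3S)-5-[(1R,3R)-1,3-dimethyl-2-methylidenecyclohexyl]-3-methylpent-1-yn-3-yl]oxy}-5-methoxy-2-(methoxymethoxy)benzaldehyde
Product: 23 4-{[(3S)-5-[(1R,3R)-1,3-dimethyl-2-methylidenecyclohexyl]-3-methylpent-1-yn-3-yl]oxy}-2-hydroxy-5-methoxybenzaldehyde
Conditions: HCl (cat.) in MeOH/THF, 0 °C to rt; aqueous work-up
Reagents that add atoms: none
Why: Acid-catalysed acetal exchange of the aryl MOM ether with methanol, eased by the ortho formyl group and done before ring closure so that the chromene never meets acid.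

Step 14
Reactants: 23 4-{[(3S)-5-[(1R,3R)-1,3-dimethyl-2-methylidenecyclohexyl]-3-methylpent-1-yn-3-yl]oxy}-2-hydroxy-5-methoxybenzaldehyde
Product: 24 (2S)-2-{2-[(1R,3R)-1,3-dimethyl-2-methylidenecyclohexyl]ethyl}-5-hydroxy-8-methoxy-2-methyl-2H-chromene-6-carbaldehyde
Conditions: Ph3PAuNTf2 (5 mol%), CH2Cl2, 0 °C to rt, dark
Reagents that add atoms: none
Why: The cationic gold complex binds the terminal alkyne and C4a attacks its terminal carbon anti to gold in a Friedel–Crafts manner; rearomatisation and protodeauration of the vinylgold species release the 2H-chromene and the catalyst. The closest known reaction type is the gold-catalysed intramolecular hydroarylation of aryl propargyl ethers to 2H-chromenes. The pyran ring closes in the 6-endo-dig mode, which for a terminal alkyne on a fully substituted propargylic carbon is preferred over 5-exo-dig closure and gives the cis C3=C4 double bond directly. No stereocentre is formed, and the C2 centre is carried over unchanged because the C2–O1 bond is not broken, in contrast to a thermal Claisen cascade through an ortho-quinone methide, which would scramble it. Site selectivity is secured because C4a is the only free position ortho to O1 (C8 bears OMe) and is activated by the flanking C5 hydroxyl and C8a ether oxygens despite the meta formyl group. Chemoselectivity over the distant 1,1-disubstituted alkene should follow from the six-membered arene attack being faster than a 1,7-enyne pathway, while low temperature, low catalyst loading and exclusion of light (2H-chromenes can ring-open photochemically) protect the product.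

Step 15
Reactants: 24 (2S)-2-{2-[(1R,3R)-1,3-dimethyl-2-methylidenecyclohexyl]ethyl}-5-hydroxy-8-methoxy-2-methyl-2H-chromene-6-carbaldehyde
Product: 26 (2S)-2-{2-[(1R,3R)-1,3-dimethyl-2-methylidenecyclohexyl]ethyl}-8-methoxy-2-methyl-2H-chromene-5,6-diol (CNP0329505.1), via aryl formate 25 (not isolated)
Conditions: 30% aq. H2O2 (1.1 equiv), NaOH (aq.), degassed THF/H2O, 0 °C, argon, dark; then aq. HCl to pH 4
Reagents that add atoms: hydrogen peroxide, OO
Why: Dakin oxidation, in which hydroperoxide adds to the ortho-hydroxy aldehyde, the electron-rich aryl group migrates to oxygen and the formate is hydrolysed in situ, turning the activating formyl group into the C6 hydroxyl without touching the alkenes, while exclusion of air and a limited amount of peroxide guard the catechol.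

## Compound list

1 | 2,6-dimethylcyclohexanone (cis/trans mixture) | CC1CCCC(C)C1=O | starting material
2 | (S)-1-phenylethylamine | C[C@H](N)c1ccccc1 | starting material
3 | methyl vinyl ketone (but-3-en-2-one) | C=CC(C)=O | starting material
4 | (1S)-N-(2,6-dimethylcyclohexylidene)-1-phenylethanamine | CC1CCCC(C)C1=N[C@@H](C)c1ccccc1 | intermediate
5 | 4-[(1R)-1,3-dimethyl-2-{[(1S)-1-phenylethyl]imino}cyclohexyl]butan-2-one | CC(=O)CC[C@@]1(C)CCCC(C)C1=N[C@@H](C)c1ccccc1 | intermediate
6 | (2R)-2,6-dimethyl-2-(3-oxobutyl)cyclohexan-1-one (C6 epimers) | CC(=O)CC[C@@]1(C)CCCC(C)C1=O | intermediate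
7 | (4aR)-8a-hydroxy-4a,8-dimethyloctahydronaphthalen-2(1H)-one | O=C1CC[C@@]2(C)CCCC(C)C2(O)C1 | intermediate
8 | (4aR,8R)-4a,8-dimethyl-4,4a,5,6,7,8-hexahydronaphthalen-2(3H)-one | O=C1CC[C@@]2(C)CCC[C@@H](C)C2=C1 | intermediate
9 | (4aR,8R)-1,8a-epoxy-4a,8-dimethyloctahydronaphthalen-2(1H)-one (epoxide diastereomers) | O=C1CC[C@@]2(C)CCC[C@@H](C)C23OC13 | intermediate
10 | 4-methylbenzenesulfonylhydrazone of 9 | Cc1ccc(cc1)S(=O)(=O)NN=C1CC[C@@]2(C)CCC[C@@H](C)C23OC13 | intermediate
11 | (2R,6R)-2-(but-3-yn-1-yl)-2,6-dimethylcyclohexan-1-one | C#CCC[C@@]1(C)CCC[C@@H](C)C1=O | intermediate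
12 | (1R,3R)-1-(but-3-yn-1-yl)-1,3-dimethyl-2-methylidenecyclohexane | C#CCC[C@@]1(C)CCC[C@@H](C)C1=C | intermediate
13 | [(1E)-4-[(1R,3R)-1,3-dimethyl-2-methylidenecyclohexyl]-2-methylbut-1-en-1-yl]dimethylalane | C[Al](C)/C=C(\C)CC[C@@]1(C)CCC[C@@H](C)C1=C | intermediate
14 | (2E)-5-[(1R,3R)-1,3-dimethyl-2-methylidenecyclohexyl]-3-methylpent-2-en-1-ol | OC/C=C(\C)CC[C@@]1(C)CCC[C@@H](C)C1=C | intermediate
15 | [(2S,3S)-3-{2-[(1R,3R)-1,3-dimethyl-2-methylidenecyclohexyl]ethyl}-3-methyloxiran-2-yl]methanol | OC[C@@H]1O[C@@]1(C)CC[C@@]2(C)CCC[C@@H](C)C2=C | intermediate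
16 | (2R,3S)-2-(chloromethyl)-3-{2-[(1R,3R)-1,3-dimethyl-2-methylidenecyclohexyl]ethyl}-3-methyloxirane | ClC[C@@H]1O[C@@]1(C)CC[C@@]2(C)CCC[C@@H](C)C2=C | intermediate
17 | (3S)-1-chloro-5-[(1R,3R)-1,3-dimethyl-2-methylidenecyclohexyl]-3-methylpent-1-en-3-ol (lithium alkoxide in the flask, alkene geometry undefined) | ClC=C[C@@](C)(O)CC[C@@]1(C)CCC[C@@H](C)C1=C | intermediate
18 | (3S)-5-[(1R,3R)-1,3-dimethyl-2-methylidenecyclohexyl]-3-methylpent-1-yn-3-ol | C#C[C@@](C)(O)CC[C@@]1(C)CCC[C@@H](C)C1=C | intermediate
19 | 3-fluoro-4-methoxyphenol | COc1ccc(O)cc1F | starting material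
20 | 4-fluoro-2-hydroxy-5-methoxybenzaldehyde | COc1cc(C=O)c(O)cc1F | intermediate
21 | 4-fluoro-5-methoxy-2-(methoxymethoxy)benzaldehyde | COCOc1cc(F)c(OC)cc1C=O | intermediate
22 | 4-{[(3S)-5-[(1R,3R)-1,3-dimethyl-2-methylidenecyclohexyl]-3-methylpent-1-yn-3-yl]oxy}-5-methoxy-2-(methoxymethoxy)benzaldehyde | C#C[C@@](C)(Oc1cc(OCOC)c(C=O)cc1OC)CC[C@@]2(C)CCC[C@@H](C)C2=C | intermediate
23 | 4-{[(3S)-5-[(1R,3R)-1,3-dimethyl-2-methylidenecyclohexyl]-3-methylpent-1-yn-3-yl]oxy}-2-hydroxy-5-methoxybenzaldehyde | C#C[C@@](C)(Oc1cc(O)c(C=O)cc1OC)CC[C@@]2(C)CCC[C@@H](C)C2=C | intermediate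
24 | (2S)-2-{2-[(1R,3R)-1,3-dimethyl-2-methylidenecyclohexyl]ethyl}-5-hydroxy-8-methoxy-2-methyl-2H-chromene-6-carbaldehyde | C=C1[C@H](C)CCC[C@]1(C)CC[C@@]1(C)C=Cc2c(O)c(C=O)cc(OC)c2O1 | intermediate
25 | (2S)-2-{2-[(1R,3R)-1,3-dimethyl-2-methylidenecyclohexyl]ethyl}-5-hydroxy-8-methoxy-2-methyl-2H-chromen-6-yl formate | C=C1[C@H](C)CCC[C@]1(C)CC[C@@]1(C)C=Cc2c(O)c(OC=O)cc(OC)c2O1 | intermediate
26 | (2S)-2-{2-[(1R,3R)-1,3-dimethyl-2-methylidenecyclohexyl]ethyl}-8-methoxy-2-methyl-2H-chromene-5,6-diol (CNP0329505.1) | C=C1[C@H](C)CCC[C@]1(C)CC[C@@]1(C)C=Cc2c(O)c(O)cc(OC)c2O1 | target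

## Step count and risks

Total steps: 15. Longest linear sequence: 13 steps (steps 1–9, then 12–15); steps 10 and 11 prepare the arene partner.

**Step 12 (aryl ether formation).** The hindered tertiary alkoxide, or traces of acetylide in equilibrium with it, may add to the formyl group faster than fluoride is displaced at the carbon flanked by OMe, so that aldehyde-consuming side reactions win. The fallback replaces the formyl activator by a nitrile, which tolerates stronger forcing. It sets out from 20: hydroxylamine hydrochloride and sodium acetate in ethanol give 4-fluoro-2-hydroxy-5-methoxybenzaldehyde oxime F1, and acetic anhydride followed by mild methanolysis of the phenol acetate dehydrates it to 4-fluoro-2-hydroxy-5-methoxybenzonitrile F2. MOMCl and i-Pr2NEt give 4-fluoro-5-methoxy-2-(methoxymethoxy)benzonitrile F3. The potassium alkoxide of 18 (KN(SiMe3)2, THF, rt to 50 °C) then displaces fluoride to give the nitrile aryl ether F4. Reduction with i-Bu2AlH in toluene at −78 °C and hydrolytic work-up returns the route at 22.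

**Step 14 (key ring closure).** The gold-activated alkyne may be intercepted by the remote methylidene group in an enyne cycloisomerisation, or the Lewis-acidic cation may ionise the tertiary propargylic C–O bond and erode the C2 configuration, or the formyl-deactivated ring may attack too slowly. The fallback forms the same C4–C4a bond by iodonium-induced cyclisation and sets out from 22. Iodine and NaHCO3 in nitromethane at rt should give the 6-endo-dig product, the 3-iodo-2H-chromene F5 (iodine adds only reversibly to the hindered methylidene group and is removed by thiosulfate work-up). Hydrodeiodination with Pd(PPh3)4 (zerovalent palladium, catalytic), formic acid and triethylamine in DMF gives the MOM-protected chromene F6. Acidic methanolysis as in step 13 returns the route at 24.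

**Step 5 (methylenation).** The carbonyl is flanked by a quaternary carbon and a methine, so addition may be slow enough that enolisation and epimerisation of the C6 methyl centre compete, or the reagent may be consumed by the acidic alkyne C–H. The fallback is a Peterson olefination and sets out from 11. The non-basic organocerium reagent from Me3SiCH2Li and CeCl3 (excess, THF, −78 °C) should add to the hindered ketone without enolisation to give the β-hydroxysilane F7. KH in THF then effects syn-elimination and returns the route at 12.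

## Further compounds

F1 | step 12 | 4-fluoro-2-hydroxy-5-methoxybenzaldehyde oxime | COc1cc(C=NO)c(O)cc1F
F2 | step 12 | 4-fluoro-2-hydroxy-5-methoxybenzonitrile | COc1cc(C#N)c(O)cc1F
F3 | step 12 | 4-fluoro-5-methoxy-2-(methoxymethoxy)benzonitrile | COCOc1cc(F)c(OC)cc1C#N
F4 | step 12 | 4-{[(3S)-5-[(1R,3R)-1,3-dimethyl-2-methylidenecyclohexyl]-3-methylpent-1-yn-3-yl]oxy}-5-methoxy-2-(methoxymethoxy)benzonitrile | C#C[C@@](C)(Oc1cc(OCOC)c(C#N)cc1OC)CC[C@@]2(C)CCC[C@@H](C)C2=C
F5 | step 14 | (2S)-2-{2-[(1R,3R)-1,3-dimethyl-2-methylidenecyclohexyl]ethyl}-3-iodo-8-methoxy-5-(methoxymethoxy)-2-methyl-2H-chromene-6-carbaldehyde | C=C1[C@H](C)CCC[C@]1(C)CC[C@@]1(C)C(I)=Cc2c(OCOC)c(C=O)cc(OC)c2O1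
F6 | step 14 | (2S)-2-{2-[(1R,3R)-1,3-dimethyl-2-methylidenecyclohexyl]ethyl}-8-methoxy-5-(methoxymethoxy)-2-methyl-2H-chromene-6-carbaldehyde | C=C1[C@H](C)CCC[C@]1(C)CC[C@@]1(C)C=Cc2c(OCOC)c(C=O)cc(OC)c2O1
F7 | step 5 | (2R,6R)-2-(but-3-yn-1-yl)-2,6-dimethyl-1-[(trimethylsilyl)methyl]cyclohexan-1-ol | C#CCC[C@@]1(C)CCC[C@@H](C)C1(O)C[Si](C)(C)C
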